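**Assumption:** Kanzonol V has no stereocentre and no E/Z-defined double bond, so "the single enantiomer given" is taken as the achiral compound as drawn. MOM = methoxymethyl.

## Retrosynthetic overview

1. The furan ring is closed last: acid removes the three MOM groups from a deoxybenzoin (aryl 2-hydroxybenzyl ketone) and cyclodehydrates it to the 2-arylbenzofuran.
2. The deoxybenzoin comes from Krapcho decarboxylation of a β-keto ester made by a crossed Claisen condensation: enolate of the prenylated arylacetate plus the activated chromene-8-carboxylic acid (key C–C bond, future C3–C2 of the furan).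
3. Arylacetate: resorcinol → bis-MOM ether → 4,6-dibromide → mono Br/Li exchange and prenylation → Pd-catalysed Reformatsky arylation.
4. Chromene acid: methyl 2,4-dihydroxybenzoate → 4-O-MOM → 2-O-(1,1-dimethylpropargyl) ether → aryl propargyl Claisen/oxa-6π cyclisation → saponification.
5. Ring order: both benzene rings are bought; pyran ring (step 7) first, furan ring (step 11) last.

## Route

**Step 1**
Reactants: 1 resorcinol
Product: 2 1,3-bis(methoxymethoxy)benzene
Conditions: NaH (2.4 equiv), MOMCl (2.4 equiv), DMF, 0 °C → rt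
Reagents that add atoms: chloromethyl methyl ether COCCl
Why: Williamson-type O-alkylation of both phenoxides; MOM survives organolithiums, enolates, Pd and 190 °C and is removed by the acid that later closes the furan.

**Step 2**
Reactants: 2 1,3-bis(methoxymethoxy)benzene
Product: 3 1,5-dibromo-2,4-bis(methoxymethoxy)benzene
Conditions: NBS (2.05 equiv), MeCN, 0 °C → rt
Reagents that add atoms: N-bromosuccinimide O=C1CCC(=O)N1Br
Why: Electrophilic aromatic bromination; each bromine enters para to one OMOM and ortho to the other (C4, C6), while C2 between the two ethers is shielded.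

**Step 3**
Reactants: 3 1,5-dibromo-2,4-bis(methoxymethoxy)benzene
Product: 5 1-bromo-2,4-bis(methoxymethoxy)-5-(3-methylbut-2-en-1-yl)benzene, via aryllithium 4 (not isolated)
Conditions: n-BuLi (1.05 equiv), THF, −78 °C; then CuBr·SMe2 (10 mol %), prenyl bromide (1.5 equiv), −78 → 0 °C
Reagents that add atoms: 1-bromo-3-methylbut-2-ene CC(C)=CCBr; n-butyllithium [Li]CCCC (lithium of 4 only)
Why: Mono bromine–lithium exchange on a symmetric dibromide (either bromine gives the same OMOM-chelated aryllithium), then copper-catalysed SN2 allylation gives the linear prenyl group.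

**Step 4**
Reactants: 5 1-bromo-2,4-bis(methoxymethoxy)-5-(3-methylbut-2-en-1-yl)benzene
Product: 6 ethyl 2-[2,4-bis(methoxymethoxy)-5-(3-methylbut-2-en-1-yl)phenyl]acetate
Conditions: BrZnCH2CO2Et (2 equiv, from ethyl bromoacetate, Zn dust, cat. TMSCl, THF), Pd2(dba)3 (2.5 mol %), XPhos (10 mol %), THF, 65 °C
Reagents that add atoms: ethyl bromoacetate CCOC(=O)CBr
Why: Pd-catalysed Negishi-type coupling of a Reformatsky reagent (ester α-arylation); the neutral zinc enolate tolerates the MOM ethers and the prenyl alkene.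

**Step 5**
Reactants: 7 methyl 2,4-dihydroxybenzoate
Product: 8 methyl 2-hydroxy-4-(methoxymethoxy)benzoate
Conditions: MOMCl (1.1 equiv), K2CO3 (1.5 equiv), acetone, 0 °C → rt
Reagents that add atoms: chloromethyl methyl ether COCCl
Why: Selective Williamson alkylation; the 2-OH is hydrogen-bonded to the ester carbonyl, so mild base alkylates only the 4-OH.

**Step 6**
Reactants: 8 methyl 2-hydroxy-4-(methoxymethoxy)benzoate
Product: 9 methyl 4-(methoxymethoxy)-2-[(2-methylbut-3-yn-2-yl)oxy]benzoate
Conditions: 3-chloro-3-methylbut-1-yne (2.5 equiv), DBU (3 equiv), CuCl2·2H2O (1 mol %), MeCN, 0 °C → rt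
Reagents that add atoms: 3-chloro-3-methylbut-1-yne CC(C)(Cl)C#C
Why: Copper-catalysed propargylic etherification (via a copper acetylide/allenylidene) of the only free phenol builds the tertiary propargyl aryl ether that simple SN2 chemistry cannot.

**Step 7**
Reactants: 9 methyl 4-(methoxymethoxy)-2-[(2-methylbut-3-yn-2-yl)oxy]benzoate
Product: 11 methyl 5-(methoxymethoxy)-2,2-dimethyl-2H-chromene-8-carboxylate, via allenylphenol 10 (not isolated)
Conditions: PhNEt2, 190 °C, 3 h
Reagents that add atoms: none
Why: Aromatic propargyl Claisen rearrangement to C3, the only free ortho carbon (C1 carries the ester), then 1,5-H shift and oxa-6π electrocyclisation give the chromene with its oxygen ortho to the ester.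

**Step 8**
Reactants: 11 methyl 5-(methoxymethoxy)-2,2-dimethyl-2H-chromene-8-carboxylate
Product: 12 5-(methoxymethoxy)-2,2-dimethyl-2H-chromene-8-carboxylic acid
Conditions: NaOH (3 equiv), THF/MeOH/H2O, 50 °C; then 1 M HCl to pH 4, 0 °C
Reagents that add atoms: sodium hydroxide [Na+].[OH-]
Why: Ester saponification; base leaves the MOM ether and chromene untouched, and the brief cold acidification is too mild to cleave MOM.

**Step 9**
Reactants: 6 ethyl 2-[2,4-bis(methoxymethoxy)-5-(3-methylbut-2-en-1-yl)phenyl]acetate; 12 5-(methoxymethoxy)-2,2-dimethyl-2H-chromene-8-carboxylic acid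
Product: 15 ethyl 2-[2,4-bis(methoxymethoxy)-5-(3-methylbut-2-en-1-yl)phenyl]-3-[5-(methoxymethoxy)-2,2-dimethyl-2H-chromen-8-yl]-3-oxopropanoate, via acylimidazole 13 (not isolated), via lithium enolate 14 (not isolated)
Conditions: 12 (1.1 equiv), CDI (1.1 equiv), THF, rt, 2 h; separately 6, LiHMDS (3.3 equiv), THF, −78 °C; combine, −78 → 0 °C; then 1 M HCl to pH 5–6, 0 °C
Reagents that add atoms: 1,1'-carbonyldiimidazole O=C(n1ccnc1)n1ccnc1 (imidazolyl of 13 only); lithium hexamethyldisilazide [Li]N([Si](C)(C)C)[Si](C)(C)C (lithium of 14 only)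
Why: Crossed Claisen condensation (C-acylation of the preformed ester enolate by the N-acylimidazole), driven by deprotonation of the β-keto ester; excess base also covers the liberated imidazole, and the new stereocentre is racemic and removed in step 10.

**Step 10**
Reactants: 15 ethyl 2-[2,4-bis(methoxymethoxy)-5-(3-methylbut-2-en-1-yl)phenyl]-3-[5-(methoxymethoxy)-2,2-dimethyl-2H-chromen-8-yl]-3-oxopropanoate
Product: 16 2-[2,4-bis(methoxymethoxy)-5-(3-methylbut-2-en-1-yl)phenyl]-1-[5-(methoxymethoxy)-2,2-dimethyl-2H-chromen-8-yl]ethan-1-one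
Conditions: LiCl (4 equiv), H2O (3 equiv), DMSO, 140 °C
Reagents that add atoms: none
Why: Krapcho dealkoxycarbonylation of an α-aryl β-keto ester under neutral conditions avoids the retro-Claisen cleavage that hydroxide would risk and keeps MOM, prenyl and chromene intact.

**Step 11**
Reactants: 16 2-[2,4-bis(methoxymethoxy)-5-(3-methylbut-2-en-1-yl)phenyl]-1-[5-(methoxymethoxy)-2,2-dimethyl-2H-chromen-8-yl]ethan-1-one
Product: 18 Kanzonol V, via triphenol ketone 17 (not isolated)
Conditions: 1.25 M HCl in MeOH, 45 °C, monitored and stopped at full conversion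
Reagents that add atoms: none
Why: Acid-catalysed methanolysis of the three MOM acetals frees the 2-hydroxybenzyl ketone, which hemiketalises and dehydrates (cyclodehydration) to the aromatic benzofuran; no stereocentre is formed.

## Compound list

1 | resorcinol | Oc1cccc(O)c1 | starting material
2 | 1,3-bis(methoxymethoxy)benzene | COCOc1cccc(OCOC)c1 | intermediate
3 | 1,5-dibromo-2,4-bis(methoxymethoxy)benzene | COCOc1cc(OCOC)c(Br)cc1Br | intermediate
4 | [5-bromo-2,4-bis(methoxymethoxy)phenyl]lithium | COCOc1cc(OCOC)c(Br)cc1[Li] | intermediate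
5 | 1-bromo-2,4-bis(methoxymethoxy)-5-(3-methylbut-2-en-1-yl)benzene | COCOc1cc(OCOC)c(CC=C(C)C)cc1Br | intermediate
6 | ethyl 2-[2,4-bis(methoxymethoxy)-5-(3-methylbut-2-en-1-yl)phenyl]acetate | CCOC(=O)Cc1cc(CC=C(C)C)c(OCOC)cc1OCOC | intermediate
7 | methyl 2,4-dihydroxybenzoate | COC(=O)c1ccc(O)cc1O | starting material
8 | methyl 2-hydroxy-4-(methoxymethoxy)benzoate | COCOc1ccc(C(=O)OC)c(O)c1 | intermediate
9 | methyl 4-(methoxymethoxy)-2-[(2-methylbut-3-yn-2-yl)oxy]benzoate | COCOc1ccc(C(=O)OC)c(OC(C)(C)C#C)c1 | intermediate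
10 | methyl 2-hydroxy-4-(methoxymethoxy)-3-(3-methylbuta-1,2-dien-1-yl)benzoate | COC(=O)c1ccc(OCOC)c(C=C=C(C)C)c1O | intermediate
11 | methyl 5-(methoxymethoxy)-2,2-dimethyl-2H-chromene-8-carboxylate | COC(=O)c1ccc(OCOC)c2C=CC(C)(C)Oc12 | intermediate
12 | 5-(methoxymethoxy)-2,2-dimethyl-2H-chromene-8-carboxylic acid | OC(=O)c1ccc(OCOC)c2C=CC(C)(C)Oc12 | intermediate
13 | (1H-imidazol-1-yl)[5-(methoxymethoxy)-2,2-dimethyl-2H-chromen-8-yl]methanone | O=C(c1ccc(OCOC)c2C=CC(C)(C)Oc12)n1ccnc1 | intermediate
14 | lithium 2-[2,4-bis(methoxymethoxy)-5-(3-methylbut-2-en-1-yl)phenyl]-1-ethoxyethen-1-olate | [Li+].CCOC([O-])=Cc1cc(CC=C(C)C)c(OCOC)cc1OCOC | intermediate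
15 | ethyl 2-[2,4-bis(methoxymethoxy)-5-(3-methylbut-2-en-1-yl)phenyl]-3-[5-(methoxymethoxy)-2,2-dimethyl-2H-chromen-8-yl]-3-oxopropanoate (racemic) | CCOC(=O)C(C(=O)c1ccc(OCOC)c2C=CC(C)(C)Oc12)c1cc(CC=C(C)C)c(OCOC)cc1OCOC | intermediate
16 | 2-[2,4-bis(methoxymethoxy)-5-(3-methylbut-2-en-1-yl)phenyl]-1-[5-(methoxymethoxy)-2,2-dimethyl-2H-chromen-8-yl]ethan-1-one | COCOc1cc(OCOC)c(CC=C(C)C)cc1CC(=O)c1ccc(OCOC)c2C=CC(C)(C)Oc12 | intermediate
17 | 2-[2,4-dihydroxy-5-(3-methylbut-2-en-1-yl)phenyl]-1-(5-hydroxy-2,2-dimethyl-2H-chromen-8-yl)ethan-1-one | CC(C)=CCc1cc(CC(=O)c2ccc(O)c3C=CC(C)(C)Oc23)c(O)cc1O | intermediate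
18 | Kanzonol V, 2-(5-hydroxy-2,2-dimethyl-2H-chromen-8-yl)-5-(3-methylbut-2-en-1-yl)-1-benzofuran-6-ol | CC(C)=CCc1cc2cc(-c3ccc(O)c4c3OC(C)(C)C=C4)oc2cc1O | target

## Summary

Total steps: 11. Longest linear sequence: 7 steps (steps 1, 2, 3, 4, 9, 10, 11; the branch through steps 5–8 is equally long).

**Three steps most likely to fail**

Step 6 (etherification of the hydrogen-bonded salicylate OH with a tertiary propargyl chloride). The phenol is a weak nucleophile and the yield may be poor. The fallback sets out from 8 and comes back at 11, replacing steps 6 and 7. Compound 8 is heated with 3-methylbut-2-enal diethyl acetal (1,1-diethoxy-3-methylbut-2-ene) and 3-picoline in p-xylene at 140 °C while ethanol distils off. Transacetalisation, loss of ethanol to the o-quinone methide and oxa-6π electrocyclisation at C3 give 11 directly; C3 is the only free ortho carbon, so the regiochemistry is unchanged. This detour makes no compound outside the list (F0).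

Step 9 (Claisen condensation with an electron-rich, ortho-substituted acyl donor). C-acylation may be slow, or O-acylation and attack of the amide base on 13 may compete. The fallback sets out from 11 (with 6) and comes back at 15, using an aldol addition and oxidation instead of an acylation. DIBAL-H in CH2Cl2 at −78 °C reduces 11 to [5-(methoxymethoxy)-2,2-dimethyl-2H-chromen-8-yl]methanol F1. MnO2 in CH2Cl2 oxidises this to 5-(methoxymethoxy)-2,2-dimethyl-2H-chromene-8-carbaldehyde F2. The lithium enolate 14 (from 6 and LDA, THF, −78 °C) adds to this far more electrophilic aldehyde to give ethyl 2-[2,4-bis(methoxymethoxy)-5-(3-methylbut-2-en-1-yl)phenyl]-3-hydroxy-3-[5-(methoxymethoxy)-2,2-dimethyl-2H-chromen-8-yl]propanoate F3 as a diastereomer mixture. Dess–Martin periodinane with NaHCO3 in CH2Cl2 oxidises this to 15.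

Step 11 (one-pot acid deprotection and furan closure). Protic acid can cyclise the ortho-prenyl phenol to a dimethylchroman or add methanol to the chromene double bond. The fallback sets out from 16 and comes back at 18, separating deprotection from ring closure and avoiding strong protic acid. ZnBr2 with n-PrSH in CH2Cl2 at 0 °C transfers the three MOM groups to sulfur within minutes and gives the triphenol ketone 17, which is isolated. Compound 17 is then dehydrated with catalytic PPTS and 4 Å molecular sieves in toluene at 60 °C to give 18. This detour makes no compound outside the list (F0).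

## Further compounds

F1 | step 9 | [5-(methoxymethoxy)-2,2-dimethyl-2H-chromen-8-yl]methanol | COCOc1ccc(CO)c2OC(C)(C)C=Cc12
F2 | step 9 | 5-(methoxymethoxy)-2,2-dimethyl-2H-chromene-8-carbaldehyde | COCOc1ccc(C=O)c2OC(C)(C)C=Cc12
F3 | step 9 | ethyl 2-[2,4-bis(methoxymethoxy)-5-(3-methylbut-2-en-1-yl)phenyl]-3-hydroxy-3-[5-(methoxymethoxy)-2,2-dimethyl-2H-chromen-8-yl]propanoate (diastereomer mixture, racemic) | CCOC(=O)C(C(O)c1ccc(OCOC)c2OC(C)(C)C=Cc12)c1cc(CC=C(C)C)c(OCOC)cc1OCOC
F0 | step 6 | none | none
F0 | step 11 | none | none
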